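The pyranone ring of the target has a single C–H, at C3, lying between the lactone carbon C2 and the aryl-bearing C4. The ring is therefore made from a furan ring by inserting that one carbon into the enol-ether bond between furan C2 and C3 of a 3-aryl-4,6,7-trimethoxybenzofuran whose 3'-hydroxyl is masked as a benzyl ether. One dibromocarbene ring expansion should forge C2–C3 and C3–C4, deliver the six-membered oxygen ring at the acetal oxidation level and leave a bromine at C3 that is removed together with the benzyl group at the end. The benzofuran itself comes from a phenacyl aryl ether by cyclodehydration.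

Key step: step 8

Remark: the target has no stereocentre and no stereogenic double bond, so it is one achiral compound and no absolute configuration has to be set; the acetal carbon created in step 8 is a stereocentre formed as a racemate and is removed at the lactone stage in step 9.

Step 1
Reactants: 1 3-bromo-4,5-dimethoxybenzaldehyde
Product: 3 3-bromo-4,5-dimethoxyphenol, via aryl formate 2 (not isolated)
Conditions: mCPBA, CH2Cl2, 0 °C → rt; aq. NaHCO3 wash; then K2CO3 (cat.), MeOH, rt
Reagents that add atoms: 3-chloroperoxybenzoic acid (mCPBA), O=C(OO)c1cccc(Cl)c1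
Why: Baeyer–Villiger oxidation of an aromatic aldehyde whose para-methoxy group favours aryl over hydride migration should give the aryl formate, which catalytic carbonate in methanol transesterifies to the phenol.

Step 2
Reactants: 3 3-bromo-4,5-dimethoxyphenol
Product: 4 1-bromo-2,3,5-trimethoxybenzene
Conditions: MeI, K2CO3, acetone, reflux
Reagents that add atoms: iodomethane, CI
Why: Williamson O-methylation of the phenoxide, the only nucleophilic site in the molecule.

Step 3
Reactants: 4 1-bromo-2,3,5-trimethoxybenzene
Product: 5 2,3,5-trimethoxyphenol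
Conditions: Pd2(dba)3 (cat.), tBuXPhos (cat.), KOH, 1,4-dioxane/H2O, 100 °C, N2; then aq. HCl
Reagents that add atoms: potassium hydroxide, [K+].[OH-]
Why: Palladium-catalysed C–O cross-coupling of an aryl bromide with hydroxide, in which the bulky biaryl phosphine favours phenol formation over diaryl ether formation, should exchange bromine for hydroxyl without touching the methyl ethers.

Step 4
Reactants: 6 1-(3-hydroxy-4-methoxyphenyl)ethan-1-one (3-hydroxy-4-methoxyacetophenone)
Product: 7 1-[3-(benzyloxy)-4-methoxyphenyl]ethan-1-one
Conditions: BnBr, K2CO3, DMF, rt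
Reagents that add atoms: benzyl bromide, BrCc1ccccc1
Why: Williamson benzylation of the phenol; the benzyl ether is chosen because it resists the alkoxide base of step 8 and leaves in the final hydrogenolysis.

Step 5
Reactants: 7 1-[3-(benzyloxy)-4-methoxyphenyl]ethan-1-one
Product: 8 1-[3-(benzyloxy)-4-methoxyphenyl]-2-bromoethan-1-one
Conditions: PhNMe3Br3 (1.0 equiv), THF, 0 °C → rt
Reagents that add atoms: phenyltrimethylammonium tribromide, C[N+](C)(C)c1ccccc1.[Br-].BrBr
Why: Acid-catalysed enol bromination of an aryl methyl ketone with a mild solid tribromide should stop at the monobromide and spare the acyl-deactivated ring and the benzyl ether.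

Step 6
Reactants: 5 2,3,5-trimethoxyphenol; 8 1-[3-(benzyloxy)-4-methoxyphenyl]-2-bromoethan-1-one
Product: 9 1-[3-(benzyloxy)-4-methoxyphenyl]-2-(2,3,5-trimethoxyphenoxy)ethan-1-one
Conditions: K2CO3, acetone, reflux, N2
Reagents that add atoms: none
Why: SN2 displacement (Williamson ether synthesis) of the reactive phenacyl bromide by the phenoxide of 5 under mild carbonate conditions.

Step 7
Reactants: 9 1-[3-(benzyloxy)-4-methoxyphenyl]-2-(2,3,5-trimethoxyphenoxy)ethan-1-one
Product: 11 3-[3-(benzyloxy)-4-methoxyphenyl]-4,6,7-trimethoxy-1-benzofuran, via dihydrobenzofuran-3-ol 10 (not isolated)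
Conditions: Bi(OTf)3 (10 mol%), 4 Å MS, CH2Cl2, 40 °C
Reagents that add atoms: none
Why: Lewis-acid-catalysed cyclodehydration (intramolecular Friedel–Crafts hydroxyalkylation, then loss of water): the only free position ortho to the ether oxygen is activated by one ortho and one para methoxy group, so ring closure should proceed under conditions mild enough to keep the benzyl ether and to avoid a 3-to-2 aryl shift.

Step 8
Reactants: 11 3-[3-(benzyloxy)-4-methoxyphenyl]-4,6,7-trimethoxy-1-benzofuran; 12 bromoform
Product: 15 racemic 4-[3-(benzyloxy)-4-methoxyphenyl]-3-bromo-2-ethoxy-5,7,8-trimethoxy-2H-chromene, via dibromocyclopropane adduct 13 (not isolated), via 3-bromochromenylium bromide 14 (not isolated)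
Conditions: CHBr3 (4 equiv), KOtBu (3.5 equiv), toluene, −20 °C → rt; then EtOH, rt; then Et3N
Reagents that add atoms: ethanol, CCO
Why: Bromoform is deprotonated and loses bromide to give singlet dibromocarbene, an electrophile that should add in a concerted [2+1] cycloaddition to the furan C2=C3 enol-ether bond of 11 to give the cis-fused adduct 13. Loss of the endo bromide is coupled to disrotatory cyclopropyl-to-allyl opening that breaks the former C2–C3 bond and gives the 3-bromochromenylium ion 14, stabilised by the ring oxygen at C2 and by the aryl group and the 5- and 7-methoxy groups at C4; ethanol then adds at C2. The closest known reaction type is the dihalocarbene ring enlargement of benzofurans and indenes to 3-halo-2-alkoxy-2H-chromenes and 2-halonaphthalenes, a relative of the Ciamician–Dennstedt rearrangement. The pyran ring is not closed by a cyclisation: it arises by one-carbon ring expansion in the 2π-electrocyclic opening of the bicyclic cyclopropyl cation, which turns the five-membered oxygen ring into the six-membered one. The only new stereocentre, the acetal carbon C2, is formed without control as a racemate and is erased in step 9. The step needs the carbene to choose the furan double bond over the methoxyarenes, which the much higher nucleophilicity of the non-benzenoid enol-ether bond should secure, and it needs ethanol to add at C2 and not at C4, which the shielding of C4 by the aryl group, the bromine and the 5-methoxy group and the reversibility of alkoxy exchange in the briefly acidic ethanol stage should secure.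

Step 9
Reactants: 15 racemic 4-[3-(benzyloxy)-4-methoxyphenyl]-3-bromo-2-ethoxy-5,7,8-trimethoxy-2H-chromene
Product: 17 4-[3-(benzyloxy)-4-methoxyphenyl]-3-bromo-5,7,8-trimethoxy-2H-chromen-2-one, via lactol 16 (not isolated)
Conditions: Jones reagent (CrO3, aq. H2SO4), acetone, 0 °C
Reagents that add atoms: water, O
Why: Jones oxidation of a cyclic acetal: the aqueous acid hydrolyses the readily ionised allylic acetal to lactol 16, which chromic acid oxidises to the lactone, removing the C2 stereocentre, while the aryl ethers and the vinyl bromide should survive at 0 °C.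

Step 10
Reactants: 17 4-[3-(benzyloxy)-4-methoxyphenyl]-3-bromo-5,7,8-trimethoxy-2H-chromen-2-one
Product: 19 3'-hydroxy-5,7,8,4'-tetramethoxy-4-phenylcoumarin, via O-benzyl coumarin 18 (not isolated)
Conditions: H2 (1 atm), 10% Pd/C, NaOAc, EtOAc/MeOH, rt
Reagents that add atoms: none
Why: Heterogeneous palladium hydrogenolysis should cleave the activated C3–Br bond (acetate takes up HBr) and then the O-benzyl bond in the same flask, while the hindered trisubstituted C3=C4 bond of the coumarin should persist under one atmosphere of hydrogen at room temperature.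

Compound list
1 | 3-bromo-4,5-dimethoxybenzaldehyde | O=Cc1cc(Br)c(OC)c(OC)c1 | starting material
2 | 3-bromo-4,5-dimethoxyphenyl formate | O=COc1cc(Br)c(OC)c(OC)c1 | intermediate (not isolated)
3 | 3-bromo-4,5-dimethoxyphenol | Oc1cc(Br)c(OC)c(OC)c1 | intermediate
4 | 1-bromo-2,3,5-trimethoxybenzene | COc1cc(Br)c(OC)c(OC)c1 | intermediate
5 | 2,3,5-trimethoxyphenol | COc1cc(O)c(OC)c(OC)c1 | intermediate
6 | 1-(3-hydroxy-4-methoxyphenyl)ethan-1-one | CC(=O)c1ccc(OC)c(O)c1 | starting material
7 | 1-[3-(benzyloxy)-4-methoxyphenyl]ethan-1-one | CC(=O)c1ccc(OC)c(OCc2ccccc2)c1 | intermediate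
8 | 1-[3-(benzyloxy)-4-methoxyphenyl]-2-bromoethan-1-one | O=C(CBr)c1ccc(OC)c(OCc2ccccc2)c1 | intermediate
9 | 1-[3-(benzyloxy)-4-methoxyphenyl]-2-(2,3,5-trimethoxyphenoxy)ethan-1-one | O=C(COc1cc(OC)cc(OC)c1OC)c1ccc(OC)c(OCc2ccccc2)c1 | intermediate
10 | racemic 3-[3-(benzyloxy)-4-methoxyphenyl]-4,6,7-trimethoxy-2,3-dihydro-1-benzofuran-3-ol | OC1(c2ccc(OC)c(OCc3ccccc3)c2)COc2c(OC)c(OC)cc(OC)c21 | intermediate (not isolated)
11 | 3-[3-(benzyloxy)-4-methoxyphenyl]-4,6,7-trimethoxy-1-benzofuran | c1oc2c(OC)c(OC)cc(OC)c2c1-c1ccc(OC)c(OCc2ccccc2)c1 | intermediate (key-step precursor)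
12 | bromoform | BrC(Br)Br | starting material
13 | racemic, cis-fused 6b-[3-(benzyloxy)-4-methoxyphenyl]-1,1-dibromo-3,4,6-trimethoxy-1a,6b-dihydro-1H-cyclopropa[b][1]benzofuran | BrC1(Br)C2Oc3c(OC)c(OC)cc(OC)c3C12c1ccc(OC)c(OCc2ccccc2)c1 | intermediate (not isolated)
14 | 4-[3-(benzyloxy)-4-methoxyphenyl]-3-bromo-5,7,8-trimethoxychromenylium bromide | [Br-].COc1cc(OC)c(OC)c2[o+]cc(Br)c(-c3ccc(OC)c(OCc4ccccc4)c3)c12 | intermediate (not isolated)
15 | racemic 4-[3-(benzyloxy)-4-methoxyphenyl]-3-bromo-2-ethoxy-5,7,8-trimethoxy-2H-chromene | CCOC1Oc2c(OC)c(OC)cc(OC)c2C(c2ccc(OC)c(OCc3ccccc3)c2)=C1Br | intermediate (key-step product)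
16 | racemic 4-[3-(benzyloxy)-4-methoxyphenyl]-3-bromo-5,7,8-trimethoxy-2H-chromen-2-ol | OC1Oc2c(OC)c(OC)cc(OC)c2C(c2ccc(OC)c(OCc3ccccc3)c2)=C1Br | intermediate (not isolated)
17 | 4-[3-(benzyloxy)-4-methoxyphenyl]-3-bromo-5,7,8-trimethoxy-2H-chromen-2-one | O=c1oc2c(OC)c(OC)cc(OC)c2c(-c2ccc(OC)c(OCc3ccccc3)c2)c1Br | intermediate
18 | 4-[3-(benzyloxy)-4-methoxyphenyl]-5,7,8-trimethoxy-2H-chromen-2-one | O=c1cc(-c2ccc(OC)c(OCc3ccccc3)c2)c2c(OC)cc(OC)c(OC)c2o1 | intermediate (not isolated)
19 | 4-(3-hydroxy-4-methoxyphenyl)-5,7,8-trimethoxy-2H-chromen-2-one (3'-hydroxy-5,7,8,4'-tetramethoxy-4-phenylcoumarin), achiral | COc1ccc(-c2cc(=O)oc3c(OC)c(OC)cc(OC)c23)cc1O | target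

Total step count: 10 steps.
Longest linear sequence: 8 steps (steps 1, 2, 3, 6, 7, 8, 9, 10, from compound 1).

Steps most likely to fail

Step 8. The carbene may add only sluggishly to the hindered, trisubstituted furan double bond, or attack the very electron-rich arenes instead. The chromenylium salt may also be captured at C4, or be hydrolysed and degraded before ethanol traps it. The fallback sets out from 5 and comes back to the route at 19; it builds the 4-arylcoumarin by cross-coupling instead of ring expansion. Phenol 5 is heated with Meldrum's acid (toluene, 100 °C) to give 3-oxo-3-(2,3,5-trimethoxyphenoxy)propanoic acid F1. Eaton's reagent at 70 °C closes F1 by intramolecular Friedel–Crafts acylation at the only free ortho position, giving 4-hydroxy-5,7,8-trimethoxy-2H-chromen-2-one F2. Tf2O and Et3N in CH2Cl2 convert F2 into 5,7,8-trimethoxy-2-oxo-2H-chromen-4-yl trifluoromethanesulfonate F3. Suzuki–Miyaura coupling of F3 with commercial (3-hydroxy-4-methoxyphenyl)boronic acid (Pd(PPh3)4, K3PO4, 1,4-dioxane, 80 °C) should give 19 directly.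

Step 7. The Lewis acid may strip the benzyl ether, or the acid may shift the aryl group from C3 to C2 of the benzofuran. The fallback sets out from 5 and comes back to the route at 11; it makes the C3–aryl bond by cross-coupling on a preformed benzofuran. Phenol 5 is O-alkylated with chloroacetic acid (aq. NaOH, reflux, then acidification) to give (2,3,5-trimethoxyphenoxy)acetic acid F4. Polyphosphoric acid at 80 °C closes the five-membered ring to 4,6,7-trimethoxy-1-benzofuran-3(2H)-one F5. Tf2O and Et3N in CH2Cl2 at −20 °C give the enol triflate 4,6,7-trimethoxy-1-benzofuran-3-yl trifluoromethanesulfonate F6. Suzuki–Miyaura coupling of F6 with commercial [3-(benzyloxy)-4-methoxyphenyl]boronic acid (Pd(PPh3)4, K3PO4, 1,4-dioxane, 80 °C) should give 11, with no acid present once the benzyl ether is in the molecule.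

Step 9. Chromic acid may over-oxidise the para-dimethoxylated A ring or the ring-opened hydroxy-enal form of the lactol. The fallback sets out from 15 and comes back to the route at 17; it separates hydrolysis from a neutral, chromium-free oxidation. PPTS in aqueous acetone hydrolyses 15 to lactol 16, which is now isolated. Silver carbonate on Celite (Fétizon oxidation, toluene, reflux) then oxidises the lactol to 17; no new compound is made.

Further compounds
F1 | step 8 | 3-oxo-3-(2,3,5-trimethoxyphenoxy)propanoic acid | O=C(O)CC(=O)Oc1cc(OC)cc(OC)c1OC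
F2 | step 8 | 4-hydroxy-5,7,8-trimethoxy-2H-chromen-2-one | O=c1cc(O)c2c(OC)cc(OC)c(OC)c2o1
F3 | step 8 | 5,7,8-trimethoxy-2-oxo-2H-chromen-4-yl trifluoromethanesulfonate | O=c1cc(OS(=O)(=O)C(F)(F)F)c2c(OC)cc(OC)c(OC)c2o1
F4 | step 7 | (2,3,5-trimethoxyphenoxy)acetic acid | O=C(O)COc1cc(OC)cc(OC)c1OC
F5 | step 7 | 4,6,7-trimethoxy-1-benzofuran-3(2H)-one | O=C1COc2c(OC)c(OC)cc(OC)c21
F6 | step 7 | 4,6,7-trimethoxy-1-benzofuran-3-yl trifluoromethanesulfonate | O=S(=O)(Oc1coc2c(OC)c(OC)cc(OC)c12)C(F)(F)F
F0 | step 9 | none | none
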